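**Retrosynthetic overview**

- The target is traced back to a 6-oxo cyclohexane that already carries every ring carbon substituent. Only late adjustments follow it: anti reduction of the C-6 ketone, ethenolysis of a propenyl group to the C-10 vinyl group, Still–Gennari construction of the C-8 ester, allylic oxidation of the isopropenyl methyl group, and release of the acid.
- That cyclohexanone is opened at two ring bonds into one acyclic allyl vinyl ether bearing an aldehyde. In the forward sense, a Claisen rearrangement forms C-5–C-10 (quaternary C-10 and C-5 by chirality transfer from one (R)-carbinol), and an intramolecular aldol addition in the same flask forms C-7–C-8.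
- Enabling feature: with C-6 as a ketone, the ring is at once a γ,δ-unsaturated ketone (C-6=O, C-5, C-10, alkenyl on C-10) and a β-hydroxy ketone (C-6=O, C-7, C-8–OH). The cyclohexane C-5 to C-10 therefore unfolds completely into a chain.
- The acyclic precursor comes from an allyl ester by enolisation to a ketene acetal phosphate and Negishi coupling with a 2-(alkoxycarbonyl)allylzinc reagent. The ester comes from an (R)-allylic alcohol made by alkyne carboalumination/acylation and CBS reduction.
- Ring order: the molecule has one ring, and it is closed in the key step.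

Key step: step 9

Numbering used in the text: ring atoms C-5 to C-10 as in elemanes (C-10 quaternary; C-9 CH2; C-8 acyloxy carbon; C-7 bears the acrylate; C-6 carbinol; C-5 bears the isopropenyl unit); β is the face of the C-10 methyl group.

Assumption: kinetic deprotonation of the β,γ-unsaturated ester of step 3 in THF gives the (E)-enolate, as saturated esters do.

**Step 1**
Reactants: 1 tert-butyl(but-3-yn-1-yloxy)dimethylsilane
Product: 2 (3E)-6-[(tert-butyldimethylsilyl)oxy]-4-methylhex-3-en-2-one
Conditions: Me3Al, Cp2ZrCl2 (25 mol%), CH2Cl2, rt; then AcCl, Pd(PPh3)4 (5 mol%), THF, 0 °C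
Reagents that add atoms: trimethylaluminium C[Al](C)C; acetyl chloride CC(Cl)=O
Why: Zirconium-catalysed syn-carboalumination (Negishi carboalumination) places methyl and aluminium cis on the alkyne, and palladium-catalysed acylation of the alkenylalane with retention should give the (E)-enone; no stereocentre is formed.

**Step 2**
Reactants: 2 (3E)-enone
Product: 3 (2R,3E)-6-[(tert-butyldimethylsilyl)oxy]-4-methylhex-3-en-2-ol
Conditions: (S)-2-methyl-CBS-oxazaborolidine (20 mol%), BH3·SMe2, THF, −30 °C
Reagents that add atoms: none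
Why: Corey–Bakshi–Shibata reduction with the (S)-oxazaborolidine (alkenyl as large group, methyl as small group) should give the (R)-carbinol by reagent control; this is the one centre from which C-10 and C-5 are later derived.

**Step 3**
Reactants: 3 (2R,3E)-allylic alcohol; 4 3-methylbut-3-enoic acid
Product: 5 (2R,3E)-6-[(tert-butyldimethylsilyl)oxy]-4-methylhex-3-en-2-yl 3-methylbut-3-enoate
Conditions: DIC, DMAP (5 mol%), CH2Cl2, 0 °C
Reagents that add atoms: none
Why: Steglich esterification acylates the secondary alcohol with retention at the carbinol carbon, and the low temperature should keep the β,γ-double bond of the acid in place.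

**Step 4**
Reactants: 5 allyl ester
Product: 6 (1E)-1-{[(2R,3E)-6-[(tert-butyldimethylsilyl)oxy]-4-methylhex-3-en-2-yl]oxy}-3-methylbuta-1,3-dien-1-yl diphenyl phosphate
Conditions: LiN(i-Pr)2, THF, −78 °C; then (PhO)2P(O)Cl, DMPU, −78 °C; cold work-up
Reagents that add atoms: diphenyl phosphorochloridate O=P(Cl)(Oc1ccccc1)Oc1ccccc1
Why: Kinetic deprotonation in THF should give the (E)-ester enolate (isopropenyl cis to the allyloxy oxygen), and O-phosphorylation traps this geometry as the ketene acetal phosphate; no stereocentre is formed, but the enol ether geometry that later sets C-5 is fixed here.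

**Step 5**
Reactants: 7 2-(bromomethyl)prop-2-enoic acid; 8 2-(trimethylsilyl)ethanol
Product: 9 2-(trimethylsilyl)ethyl 2-(bromomethyl)prop-2-enoate
Conditions: DIC, DMAP (cat.), CH2Cl2, 0 °C
Reagents that add atoms: none
Why: Steglich esterification installs the fluoride-cleavable 2-(trimethylsilyl)ethyl ester that protects the future acid to the end; no stereocentre is formed.

**Step 6**
Reactants: 6 ketene acetal phosphate; 9 2-(trimethylsilyl)ethyl 2-(bromomethyl)prop-2-enoate
Product: 11 2-(trimethylsilyl)ethyl (4Z)-4-{[(2R,3E)-6-[(tert-butyldimethylsilyl)oxy]-4-methylhex-3-en-2-yl]oxy}-6-methyl-2-methylidenehepta-4,6-dienoate, via allylzinc bromide 10 (not isolated)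
Conditions: Zn dust, THF, 0 °C (9 to 10); then 6, Pd(PPh3)4 (5 mol%), THF, 0 °C to rt
Reagents that add atoms: none
Why: Zinc insertion gives a symmetrical 2-(alkoxycarbonyl)allylzinc reagent, and its Negishi coupling replaces the phosphate with retention of the double-bond geometry to give the (Z)-enol ether with C-6–C-7 in place; the low temperature should keep the allyl vinyl ether from rearranging.

**Step 7**
Reactants: 11 silyl-protected dienyl allyl ether
Product: 12 2-(trimethylsilyl)ethyl (4Z)-4-{[(2R,3E)-6-hydroxy-4-methylhex-3-en-2-yl]oxy}-6-methyl-2-methylidenehepta-4,6-dienoate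
Conditions: HF·pyridine, pyridine, THF, 0 °C
Reagents that add atoms: none
Why: Pyridine-buffered fluoride desilylation should remove the primary silyl ether without hydrolysing the enol ether or touching the 2-(trimethylsilyl)ethyl ester.

**Step 8**
Reactants: 12 primary alcohol
Product: 13 2-(trimethylsilyl)ethyl (4Z)-6-methyl-2-methylidene-4-{[(2R,3E)-4-methyl-6-oxohex-3-en-2-yl]oxy}hepta-4,6-dienoate
Conditions: Dess–Martin periodinane, NaHCO3, CH2Cl2, 0 °C; used at once
Reagents that add atoms: none
Why: Dess–Martin oxidation under bicarbonate buffer gives the β,γ-unsaturated aldehyde without strong acid or amine base, so neither the enol ether nor the skipped alkene should isomerise.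

**Step 9**
Reactants: 13 aldehyde-bearing allyl vinyl ether
Product: 15 2-(trimethylsilyl)ethyl 2-[(1R,3S,4S,6S)-6-hydroxy-4-methyl-2-oxo-3-(prop-1-en-2-yl)-4-[(1E)-prop-1-en-1-yl]cyclohexyl]prop-2-enoate, via keto aldehyde 14 (not isolated)
Conditions: PhMe (0.01 M), BHT (cat.), base-washed glass, 100 °C; then −78 °C, KN(SiMe3)2 (1.05 equiv), THF; AcOH quench at −78 °C
Reagents that add atoms: none
Why: On heating, 13 should undergo a Claisen ([3,3]-sigmatropic) rearrangement through a chair transition state with the carbinol methyl group equatorial, so that the (R)-carbinol centre, the (E)-trisubstituted alkene (C-10 methyl axial) and the (Z)-enol ether (isopropenyl axial) together fix the S configuration at the new quaternary C-10 and at C-5 and leave an (E)-propenyl group; this forms the C-5–C-10 bond and releases the C-6 ketone next to the doubly activated C-7 methylene in 14. Added at −78 °C, KN(SiMe3)2 should remove the most acidic proton (C-7, flanked by the ketone and the acrylate alkene), and the potassium enolate closes the cyclohexane by a 6-(enolendo)-exo-trig intramolecular aldol addition to the C-8 aldehyde, forming the C-7–C-8 bond. The closest known reaction types are the thermal Claisen rearrangement of ketone-derived allyl vinyl ethers to vicinal quaternary–tertiary centres and the base-mediated aldol cyclisation of 1,5-keto aldehydes to 3-hydroxycyclohexanones. C-7 and C-8 are set by the ring: the (Z)-enolate places the acrylate equatorial, and the reversibly formed potassium aldolate should settle in the chair with the C-5, C-7 and C-8 substituents all equatorial (C-10 methyl axial), that is 7,8-trans. The step needs the rearrangement to outrun isomerisation of the β,γ-unsaturated aldehyde and needs enolisation at C-7, not at C-5 or C-9; neutral dilute conditions with no base until the allyl ether is consumed, and the higher acidity and lower hindrance of the C-7 methylene, secure this.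

**Step 10**
Reactants: 15 β-hydroxy ketone
Product: 16 2-(trimethylsilyl)ethyl 2-[(1R,2S,3S,4S,6S)-2,6-dihydroxy-4-methyl-3-(prop-1-en-2-yl)-4-[(1E)-prop-1-en-1-yl]cyclohexyl]prop-2-enoate
Conditions: Me4NBH(OAc)3, MeCN–AcOH, −30 °C
Reagents that add atoms: none
Why: Evans–Saksena reduction should deliver hydride to the α-face of the C-6 carbonyl, away from the axial C-10 methyl group that blocks axial attack, giving the axial 6β-alcohol (1,3-anti diol) and leaving the acrylate ester untouched.

**Step 11**
Reactants: 16 propenyl diol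
Product: 17 2-(trimethylsilyl)ethyl 2-[(1R,2S,3S,4S,6S)-4-ethenyl-2,6-dihydroxy-4-methyl-3-(prop-1-en-2-yl)cyclohexyl]prop-2-enoate
Conditions: second-generation Hoveyda–Grubbs catalyst (10 mol%), ethylene (5 bar), PhMe, 50 °C
Reagents that add atoms: ethylene C=C
Why: Ethenolysis (olefin cross-metathesis with ethylene) should trim the propenyl group to the C-10 vinyl group with loss of propene, since the isopropenyl and acrylate alkenes can only exchange methylidene for methylidene; no stereocentre is touched.

**Step 12**
Reactants: 18 methyl 2-[bis(2,2,2-trifluoroethoxy)phosphoryl]propanoate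
Product: 19 2-[bis(2,2,2-trifluoroethoxy)phosphoryl]propanoic acid
Conditions: Me3SnOH, ClCH2CH2Cl, 70 °C; 1 M HCl work-up
Reagents that add atoms: trimethyltin hydroxide C[Sn](C)(C)O
Why: Trimethyltin hydroxide effects a mild ester hydrolysis of the methyl ester that should spare the base-labile trifluoroethyl phosphonate esters; the α-carbon is racemic and becomes planar later.

**Step 13**
Reactants: 17 vinyl diol; 19 phosphonopropanoic acid
Product: 20 8-O-{2-[bis(2,2,2-trifluoroethoxy)phosphoryl]propanoyl} derivative of 17 (mixture of epimers at the phosphonate carbon)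
Conditions: EDC·HCl, DMAP (10 mol%), CH2Cl2, 0 °C to rt
Reagents that add atoms: none
Why: Steglich esterification should occur at the equatorial C-8 hydroxyl, because the axial C-6 hydroxyl is flanked by two branched carbons and is syn-axial to the C-10 methyl group.

**Step 14**
Reactants: 20 phosphonate ester; 21 2-oxoethyl acetate
Product: 22 8-O-[(2Z)-4-acetoxy-2-methylbut-2-enoyl] derivative of 17
Conditions: KN(SiMe3)2 (1.0 equiv), 18-crown-6, THF, −78 °C; then 21, −78 °C
Reagents that add atoms: none
Why: Still–Gennari olefination of the trifluoroethyl phosphonate under kinetic control should give the (Z)-trisubstituted enoate (ester and acetoxymethyl group cis); the phosphonate is far more acidic than the free C-6 hydroxyl, so one equivalent of base suffices.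

**Step 15**
Reactants: 22 isopropenyl compound
Product: 23 2-(trimethylsilyl)ethyl ester of the target
Conditions: SeO2 (30 mol%), t-BuOOH, CH2Cl2, 0 °C to rt
Reagents that add atoms: selenium dioxide O=[Se]=O (oxygen relay); tert-butyl hydroperoxide CC(C)(C)OO (terminal oxygen source)
Why: Selenium dioxide allylic oxidation (ene reaction, then [2,3]-sigmatropic shift) should act on the only electron-rich alkene with allylic hydrogens, the 1,1-disubstituted isopropenyl group, at its methyl group and not at the hindered C-5 methine, giving the 2-substituted allylic alcohol.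

**Step 16**
Reactants: 23 2-(trimethylsilyl)ethyl ester
Product: 24 target acid
Conditions: (Me2N)3S+ Me3SiF2− (TASF), DMF, 0 °C; aqueous NH4Cl work-up
Reagents that add atoms: none
Why: Fluoride-induced β-elimination of the 2-(trimethylsilyl)ethyl ester should release the acid under nearly neutral conditions that leave the acetate, the (Z)-enoate ester and the γ-hydroxy acid array untouched.

**Compound list**

1 | tert-butyl(but-3-yn-1-yloxy)dimethylsilane | C#CCCO[Si](C)(C)C(C)(C)C | starting material
2 | (3E)-6-[(tert-butyldimethylsilyl)oxy]-4-methylhex-3-en-2-one | CC(=O)/C=C(\C)CCO[Si](C)(C)C(C)(C)C | intermediate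
3 | (2R,3E)-6-[(tert-butyldimethylsilyl)oxy]-4-methylhex-3-en-2-ol | C[C@@H](O)/C=C(\C)CCO[Si](C)(C)C(C)(C)C | intermediate
4 | 3-methylbut-3-enoic acid | C=C(C)CC(=O)O | starting material
5 | (2R,3E)-6-[(tert-butyldimethylsilyl)oxy]-4-methylhex-3-en-2-yl 3-methylbut-3-enoate | C[C@H](/C=C(\C)CCO[Si](C)(C)C(C)(C)C)OC(=O)CC(C)=C | intermediate
6 | (1E)-1-{[(2R,3E)-6-[(tert-butyldimethylsilyl)oxy]-4-methylhex-3-en-2-yl]oxy}-3-methylbuta-1,3-dien-1-yl diphenyl phosphate | C[C@H](/C=C(\C)CCO[Si](C)(C)C(C)(C)C)O/C(OP(=O)(Oc1ccccc1)Oc1ccccc1)=C\C(C)=C | intermediate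
7 | 2-(bromomethyl)prop-2-enoic acid | C=C(CBr)C(=O)O | starting material
8 | 2-(trimethylsilyl)ethanol | C[Si](C)(C)CCO | starting material
9 | 2-(trimethylsilyl)ethyl 2-(bromomethyl)prop-2-enoate | C=C(CBr)C(=O)OCC[Si](C)(C)C | intermediate
10 | bromo{2-[(2-(trimethylsilyl)ethoxy)carbonyl]prop-2-en-1-yl}zinc | C=C(C[Zn]Br)C(=O)OCC[Si](C)(C)C | intermediate (not isolated)
11 | 2-(trimethylsilyl)ethyl (4Z)-4-{[(2R,3E)-6-[(tert-butyldimethylsilyl)oxy]-4-methylhex-3-en-2-yl]oxy}-6-methyl-2-methylidenehepta-4,6-dienoate | C[C@H](/C=C(\C)CCO[Si](C)(C)C(C)(C)C)O/C(CC(=C)C(=O)OCC[Si](C)(C)C)=C\C(C)=C | intermediate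
12 | 2-(trimethylsilyl)ethyl (4Z)-4-{[(2R,3E)-6-hydroxy-4-methylhex-3-en-2-yl]oxy}-6-methyl-2-methylidenehepta-4,6-dienoate | C[C@H](/C=C(\C)CCO)O/C(CC(=C)C(=O)OCC[Si](C)(C)C)=C\C(C)=C | intermediate
13 | 2-(trimethylsilyl)ethyl (4Z)-6-methyl-2-methylidene-4-{[(2R,3E)-4-methyl-6-oxohex-3-en-2-yl]oxy}hepta-4,6-dienoate | C[C@H](/C=C(\C)CC=O)O/C(CC(=C)C(=O)OCC[Si](C)(C)C)=C\C(C)=C | intermediate
14 | 2-(trimethylsilyl)ethyl (5S,6S,7E)-6-methyl-2-methylidene-4-oxo-6-(2-oxoethyl)-5-(prop-1-en-2-yl)non-7-enoate | C/C=C/[C@](C)(CC=O)[C@H](C(C)=C)C(=O)CC(=C)C(=O)OCC[Si](C)(C)C | intermediate (not isolated)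
15 | 2-(trimethylsilyl)ethyl 2-[(1R,3S,4S,6S)-6-hydroxy-4-methyl-2-oxo-3-(prop-1-en-2-yl)-4-[(1E)-prop-1-en-1-yl]cyclohexyl]prop-2-enoate (C-10 methyl, C-5 isopropenyl and C-7 acrylate β; C-8 hydroxyl and C-10 propenyl α) | C/C=C/[C@]1(C)C[C@H](O)[C@@H](C(=C)C(=O)OCC[Si](C)(C)C)C(=O)[C@H]1C(C)=C | intermediate
16 | 2-(trimethylsilyl)ethyl 2-[(1R,2S,3S,4S,6S)-2,6-dihydroxy-4-methyl-3-(prop-1-en-2-yl)-4-[(1E)-prop-1-en-1-yl]cyclohexyl]prop-2-enoate (6β-OH, 8α-OH) | C/C=C/[C@]1(C)C[C@H](O)[C@@H](C(=C)C(=O)OCC[Si](C)(C)C)[C@@H](O)[C@H]1C(C)=C | intermediate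
17 | 2-(trimethylsilyl)ethyl 2-[(1R,2S,3S,4S,6S)-4-ethenyl-2,6-dihydroxy-4-methyl-3-(prop-1-en-2-yl)cyclohexyl]prop-2-enoate | C=C[C@]1(C)C[C@H](O)[C@@H](C(=C)C(=O)OCC[Si](C)(C)C)[C@@H](O)[C@H]1C(C)=C | intermediate
18 | methyl 2-[bis(2,2,2-trifluoroethoxy)phosphoryl]propanoate | COC(=O)C(C)P(=O)(OCC(F)(F)F)OCC(F)(F)F | starting material
19 | 2-[bis(2,2,2-trifluoroethoxy)phosphoryl]propanoic acid | CC(C(=O)O)P(=O)(OCC(F)(F)F)OCC(F)(F)F | intermediate
20 | 8-O-{2-[bis(2,2,2-trifluoroethoxy)phosphoryl]propanoyl} derivative of 17 (epimers at the phosphonate carbon) | C=C[C@]1(C)C[C@H](OC(=O)C(C)P(=O)(OCC(F)(F)F)OCC(F)(F)F)[C@@H](C(=C)C(=O)OCC[Si](C)(C)C)[C@@H](O)[C@H]1C(C)=C | intermediate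
21 | 2-oxoethyl acetate | CC(=O)OCC=O | starting material
22 | 8-O-[(2Z)-4-acetoxy-2-methylbut-2-enoyl] derivative of 17 | C=C[C@]1(C)C[C@H](OC(=O)/C(C)=C\COC(C)=O)[C@@H](C(=C)C(=O)OCC[Si](C)(C)C)[C@@H](O)[C@H]1C(C)=C | intermediate
23 | 2-(trimethylsilyl)ethyl ester of the target (hydroxyl on the former isopropenyl methyl) | C=C[C@]1(C)C[C@H](OC(=O)/C(C)=C\COC(C)=O)[C@@H](C(=C)C(=O)OCC[Si](C)(C)C)[C@@H](O)[C@H]1C(=C)CO | intermediate
24 | 2-[(1S,2S,3R,4S,6S)-6-{[(2Z)-4-(acetyloxy)-2-methylbut-2-enoyl]oxy}-4-ethenyl-2-hydroxy-3-(3-hydroxyprop-1-en-2-yl)-4-methylcyclohexyl]prop-2-enoic acid (CNP0261293.3) | C=C[C@]1(C)C[C@H](OC(=O)/C(C)=C\COC(C)=O)[C@@H](C(=C)C(=O)O)[C@@H](O)[C@H]1C(=C)CO | target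

**Step count and risks**

Total step count: 16. Longest linear sequence: 14 steps (steps 1–4, 6–11, 13–16).

Steps most likely to fail:

1. Step 4 (with the coupling in step 6 that depends on it). Enolate geometry may erode, which would invert C-5 relative to C-10, or the allyl ketene acetal phosphate may rearrange or hydrolyse before it is coupled. The fallback builds the (Z)-enol ether by C–O cross-coupling of a geometrically defined bromodiene. It sets out from 3 (with 9 for the zinc reagent) and returns at 11. Commercial methacrolein is converted by Corey–Fuchs dibromo-olefination (CBr4, PPh3, CH2Cl2, 0 °C) into 1,1-dibromo-3-methylbuta-1,3-diene F1. Trans-selective Negishi mono-coupling with allylzinc bromide 10 (Pd(PPh3)4, THF, 0 °C) should replace the bromine trans to the isopropenyl group and give 2-(trimethylsilyl)ethyl (4Z)-4-bromo-6-methyl-2-methylidenehepta-4,6-dienoate F2. Copper-catalysed vinylation of alcohol 3 with F2 (CuI, 3,4,7,8-tetramethyl-1,10-phenanthroline, Cs2CO3, PhMe, lowest workable temperature) should then give 11 with retention of the alkene geometry.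

2. Step 9. The β,γ-unsaturated aldehyde may isomerise or fragment before the rearrangement is complete, or the aldol closure may show poor diastereocontrol. The fallback separates the two bond formations so that the sensitive aldehyde never meets the allyl vinyl ether. It sets out from 11 and returns at 14. Heating 11 (PhMe, 100 °C) should give the Claisen product 2-(trimethylsilyl)ethyl (5S,6S,7E)-6-{2-[(tert-butyldimethylsilyl)oxy]ethyl}-6-methyl-2-methylidene-4-oxo-5-(prop-1-en-2-yl)non-7-enoate F3. Desilylation (HF·pyridine, pyridine, THF) gives the keto alcohol 2-(trimethylsilyl)ethyl (5S,6S,7E)-6-(2-hydroxyethyl)-6-methyl-2-methylidene-4-oxo-5-(prop-1-en-2-yl)non-7-enoate F4. Dess–Martin oxidation gives 14, now isolated, which is closed to 15 in a separate aldol step (catalytic DBU, PhMe, 0 °C, or the second stage of step 9).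

3. Step 15. Site selectivity of the allylic oxidation may be poor, or the new alcohol may over-oxidise to the enal. The fallback uses a Schenck ene reaction with singlet oxygen. It sets out from 22 and returns at 23. Photooxygenation (O2, tetraphenylporphyrin, hν, CH2Cl2, 0 °C) should add oxygen at the methylene terminus of the isopropenyl group with shift of the double bond, giving the allylic hydroperoxide F5 (hydroperoxide analogue of 23). Reduction with PPh3 then gives 23.

**Further compounds**

F1 | step 4 | 1,1-dibromo-3-methylbuta-1,3-diene | C=C(C)C=C(Br)Br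
F2 | step 4 | 2-(trimethylsilyl)ethyl (4Z)-4-bromo-6-methyl-2-methylidenehepta-4,6-dienoate | C=C(C)/C=C(\Br)CC(=C)C(=O)OCC[Si](C)(C)C
F3 | step 9 | 2-(trimethylsilyl)ethyl (5S,6S,7E)-6-{2-[(tert-butyldimethylsilyl)oxy]ethyl}-6-methyl-2-methylidene-4-oxo-5-(prop-1-en-2-yl)non-7-enoate | C/C=C/[C@](C)(CCO[Si](C)(C)C(C)(C)C)[C@H](C(C)=C)C(=O)CC(=C)C(=O)OCC[Si](C)(C)C
F4 | step 9 | 2-(trimethylsilyl)ethyl (5S,6S,7E)-6-(2-hydroxyethyl)-6-methyl-2-methylidene-4-oxo-5-(prop-1-en-2-yl)non-7-enoate | C/C=C/[C@](C)(CCO)[C@H](C(C)=C)C(=O)CC(=C)C(=O)OCC[Si](C)(C)C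
F5 | step 15 | allylic hydroperoxide corresponding to 23 (OOH in place of the primary allylic OH) | C=C[C@]1(C)C[C@H](OC(=O)/C(C)=C\COC(C)=O)[C@@H](C(=C)C(=O)OCC[Si](C)(C)C)[C@@H](O)[C@H]1C(=C)COO
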